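**Retrosynthetic overview**
- The quinone (ring B) comes from air oxidation of the hydroquinone released when the tris-benzyl ether of the (S)-isoflavan is hydrogenolysed.
- Ring C is the only ring built: its O1–C2 bond is closed by an enantioselective anti-Markovnikov (6-endo) hydroetherification of a 2-(2-arylallyl)phenol, which sets C3 in the same step.
- The 2-(2-arylallyl)phenol comes from an aromatic Claisen rearrangement of an aryl 2-arylallyl ether, itself made by Mitsunobu union of the ring A phenol with the ring B allyl alcohol.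
- The ring A phenol comes from 2,6-dimethoxyphenol (benzylation, bromination, hydroxylation); the ring B allyl alcohol comes from 2,3-dimethoxyhydroquinone (benzylation, bromination, carbomagnesiation of propargyl alcohol).
- Rings A and B are bought as arenes; ring C is formed in the penultimate step.

Assumption: 2,3-dimethoxybenzene-1,4-diol is bought as such (it is the reduced form of the commercial 2,3-dimethoxy-1,4-benzoquinone).

The target's stereocentre is (S): at C3 the CIP order is C2 (O,H,H) > quinone carbon (C,C,C) > C4 (C,H,H) > H.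

**Step 1**
Reactants: 1 2,6-dimethoxyphenol
Product: 2 2-(benzyloxy)-1,3-dimethoxybenzene
Conditions: BnBr (1.1 equiv), K2CO3, DMF, 60 °C
Reagents that add atoms: benzyl bromide, BrCc1ccccc1
Why: Williamson ether synthesis on the phenoxide masks the future 7-OH as a benzyl ether that is removed together with the other benzyl groups in the last step.

**Step 2**
Reactants: 2 2-(benzyloxy)-1,3-dimethoxybenzene
Product: 3 2-(benzyloxy)-4-bromo-1,3-dimethoxybenzene
Conditions: NBS (1.0 equiv), MeCN, 0 °C to rt, dark
Reagents that add atoms: N-bromosuccinimide, O=C1CCC(=O)N1Br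
Why: Electrophilic aromatic bromination of a 1,2,3-trialkoxybenzene goes para to a flanking methoxy group (C4) because the twisted central alkoxy group is a poor donor to its own para position.

**Step 3**
Reactants: 3 2-(benzyloxy)-4-bromo-1,3-dimethoxybenzene
Product: 4 3-(benzyloxy)-2,4-dimethoxyphenol
Conditions: Pd2(dba)3 (1 mol%), tBuXPhos (4 mol%), KOH (3 equiv), 1,4-dioxane/H2O, 100 °C; then aq HCl
Reagents that add atoms: potassium hydroxide, [K+].[OH-]
Why: Palladium-catalysed hydroxylation of an aryl bromide (Buchwald-type C–O coupling; oxidative addition to zerovalent palladium, then C–O reductive elimination from the bulky biarylphosphine complex) tolerates electron-rich ortho-alkoxy substrates and leaves the ethers untouched.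

**Step 4**
Reactants: 5 2,3-dimethoxybenzene-1,4-diol
Product: 6 1,4-bis(benzyloxy)-2,3-dimethoxybenzene
Conditions: BnBr (2.3 equiv), K2CO3, DMF, 60 °C, N2
Reagents that add atoms: benzyl bromide, BrCc1ccccc1
Why: Double Williamson ether synthesis under inert gas stores the quinone oxidation level as a hydroquinone bis-benzyl ether.

**Step 5**
Reactants: 6 1,4-bis(benzyloxy)-2,3-dimethoxybenzene
Product: 7 1,4-bis(benzyloxy)-5-bromo-2,3-dimethoxybenzene
Conditions: NBS (1.0 equiv), MeCN, 0 °C, dark
Reagents that add atoms: N-bromosuccinimide, O=C1CCC(=O)N1Br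
Why: Electrophilic aromatic bromination of the tetra-alkoxybenzene can give only one monobromide because the two free ring positions are equivalent by symmetry, and one equivalent of NBS limits dibromination.

**Step 6**
Reactants: 7 1,4-bis(benzyloxy)-5-bromo-2,3-dimethoxybenzene; 8 prop-2-yn-1-ol
Product: 11 2-[2,5-bis(benzyloxy)-3,4-dimethoxyphenyl]prop-2-en-1-ol, via arylmagnesium bromide 9 (not isolated), via oxamagnesole chelate 10 (not isolated)
Conditions: Mg, LiCl, THF, 50 °C; then 8 pre-treated with i-PrMgCl (1.0 equiv, THF, −20 °C), CuI (10 mol%), −20 °C to rt; aq NH4Cl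
Reagents that add atoms: none
Why: Copper-catalysed anti-carbomagnesiation of the propargylic magnesium alkoxide (Duboudin-type reaction) puts the aryl group on the internal alkyne carbon through the five-membered magnesium chelate, so protonolysis gives the 2-arylallyl alcohol.

**Step 7**
Reactants: 4 3-(benzyloxy)-2,4-dimethoxyphenol; 11 2-[2,5-bis(benzyloxy)-3,4-dimethoxyphenyl]prop-2-en-1-ol
Product: 12 1,4-bis(benzyloxy)-5-{3-[3-(benzyloxy)-2,4-dimethoxyphenoxy]prop-1-en-2-yl}-2,3-dimethoxybenzene
Conditions: PPh3, DIAD, THF, 0 °C to rt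
Reagents that add atoms: none
Why: Mitsunobu etherification of a phenol with a primary allylic alcohol is reliable here because the 2-arylallyl unit is symmetric, so direct and allylic-transposed substitution give the same ether.

**Step 8**
Reactants: 12 1,4-bis(benzyloxy)-5-{3-[3-(benzyloxy)-2,4-dimethoxyphenoxy]prop-1-en-2-yl}-2,3-dimethoxybenzene
Product: 13 3-(benzyloxy)-6-{2-[2,5-bis(benzyloxy)-3,4-dimethoxyphenyl]prop-2-en-1-yl}-2,4-dimethoxyphenol
Conditions: PhNEt2, 185 °C, Ar
Reagents that add atoms: none
Why: Aromatic Claisen rearrangement ([3,3]-sigmatropic shift, then tautomerisation) can end only at the single unsubstituted ortho carbon, since the other ortho and the para positions carry methoxy groups, and the basic solvent suppresses acid-catalysed Markovnikov ring closure of the product.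

**Step 9**
Reactants: 13 3-(benzyloxy)-6-{2-[2,5-bis(benzyloxy)-3,4-dimethoxyphenyl]prop-2-en-1-yl}-2,4-dimethoxyphenol
Product: 14 (3S)-7-(benzyloxy)-3-[2,5-bis(benzyloxy)-3,4-dimethoxyphenyl]-6,8-dimethoxy-3,4-dihydro-2H-chromene
Conditions: 9-mesityl-3,6-di-tert-butyl-10-phenylacridinium tetrafluoroborate (5 mol%), chiral β-turn peptide thiol Boc-Cys-Pro-Aib-Phe-NMe2 (15 mol%; Pro of the opposite series to Cys and Phe; enantiomer chosen to give the S product), 2,6-lutidine (20 mol%), PhCF3, 450 nm LEDs, −20 °C, Ar
Reagents that add atoms: none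
Why: Proposed new method: a catalytic enantioselective anti-Markovnikov intramolecular hydroetherification in which the photoexcited acridinium oxidises the electron-rich 1,1-disubstituted aryl alkene to its radical cation, the tethered phenol adds 6-endo to the terminal CH2 (forming the O1–C2 bond and ring C; the 5-exo Markovnikov mode would leave a primary radical), lutidine removes the proton to leave the tertiary benzylic C3 radical, and the peptide thiol, hydrogen-bonded to the neighbouring ether oxygens, delivers H to the Re face of that radical (C2 > aryl > C4) to set (S)-C3 while the thiyl radical is reduced by the acridine radical to close both cycles; the closest known reaction type is the racemic acridinium/thiol anti-Markovnikov hydroetherification of alkenols combined with peptide-thiol enantioselective hydrogen-atom transfer to prochiral radicals.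

**Step 10**
Reactants: 14 (3S)-7-(benzyloxy)-3-[2,5-bis(benzyloxy)-3,4-dimethoxyphenyl]-6,8-dimethoxy-3,4-dihydro-2H-chromene
Product: 16 2,3-dimethoxy-5-[(3S)-7-hydroxy-6,8-dimethoxy-3,4-dihydro-2H-chromen-3-yl]cyclohexa-2,5-diene-1,4-dione, via hydroquinone 15 (not isolated)
Conditions: H2 (1 atm), Pd/C (10 wt%), EtOAc/MeOH, rt; filter; then O2 (balloon), rt
Reagents that add atoms: none
Why: Catalytic hydrogenolysis cleaves all three benzyl ethers, and autoxidation then converts only the 2,3-dimethoxyhydroquinone to the quinone, because the para-alkylated 7-OH monophenol of ring A is inert to O2 under neutral conditions and the C3 stereocentre is not involved.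

**Compound list**
1 | 2,6-dimethoxyphenol | COc1cccc(OC)c1O | starting material
2 | 2-(benzyloxy)-1,3-dimethoxybenzene | COc1cccc(OC)c1OCc1ccccc1 | intermediate
3 | 2-(benzyloxy)-4-bromo-1,3-dimethoxybenzene | COc1ccc(Br)c(OC)c1OCc1ccccc1 | intermediate
4 | 3-(benzyloxy)-2,4-dimethoxyphenol | COc1ccc(O)c(OC)c1OCc1ccccc1 | intermediate
5 | 2,3-dimethoxybenzene-1,4-diol | COc1c(O)ccc(O)c1OC | starting material
6 | 1,4-bis(benzyloxy)-2,3-dimethoxybenzene | COc1c(OCc2ccccc2)ccc(OCc2ccccc2)c1OC | intermediate
7 | 1,4-bis(benzyloxy)-5-bromo-2,3-dimethoxybenzene | COc1c(OCc2ccccc2)cc(Br)c(OCc2ccccc2)c1OC | intermediate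
8 | prop-2-yn-1-ol | C#CCO | starting material
9 | [2,5-bis(benzyloxy)-3,4-dimethoxyphenyl]magnesium bromide | COc1c(OCc2ccccc2)cc([Mg]Br)c(OCc2ccccc2)c1OC | intermediate (not isolated)
10 | 4-[2,5-bis(benzyloxy)-3,4-dimethoxyphenyl]-2,5-dihydro-1,2-oxamagnesole (cyclic alkenylmagnesium alkoxide) | COc1c(OCc2ccccc2)cc(C2=C[Mg]OC2)c(OCc2ccccc2)c1OC | intermediate (not isolated)
11 | 2-[2,5-bis(benzyloxy)-3,4-dimethoxyphenyl]prop-2-en-1-ol | C=C(CO)c1cc(OCc2ccccc2)c(OC)c(OC)c1OCc1ccccc1 | intermediate
12 | 1,4-bis(benzyloxy)-5-{3-[3-(benzyloxy)-2,4-dimethoxyphenoxy]prop-1-en-2-yl}-2,3-dimethoxybenzene | C=C(COc1ccc(OC)c(OCc2ccccc2)c1OC)c1cc(OCc2ccccc2)c(OC)c(OC)c1OCc1ccccc1 | intermediate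
13 | 3-(benzyloxy)-6-{2-[2,5-bis(benzyloxy)-3,4-dimethoxyphenyl]prop-2-en-1-yl}-2,4-dimethoxyphenol | C=C(Cc1cc(OC)c(OCc2ccccc2)c(OC)c1O)c1cc(OCc2ccccc2)c(OC)c(OC)c1OCc1ccccc1 | intermediate
14 | (3S)-7-(benzyloxy)-3-[2,5-bis(benzyloxy)-3,4-dimethoxyphenyl]-6,8-dimethoxy-3,4-dihydro-2H-chromene | COc1c(OC)c(OCc2ccccc2)c([C@H]2COc3c(cc(OC)c(OCc4ccccc4)c3OC)C2)cc1OCc1ccccc1 | intermediate
15 | 2,3-dimethoxy-5-[(3S)-7-hydroxy-6,8-dimethoxy-3,4-dihydro-2H-chromen-3-yl]benzene-1,4-diol | COc1c(OC)c(O)c([C@H]2COc3c(cc(OC)c(O)c3OC)C2)cc1O | intermediate (not isolated)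
16 | 2,3-dimethoxy-5-[(3S)-7-hydroxy-6,8-dimethoxy-3,4-dihydro-2H-chromen-3-yl]cyclohexa-2,5-diene-1,4-dione | COC1=C(OC)C(=O)C([C@H]2COc3c(cc(OC)c(O)c3OC)C2)=CC1=O | target

**Step count**
Total steps: 10. Longest linear sequence: 7 (steps 1, 2, 3, 7, 8, 9, 10; the ring B branch through steps 4, 5, 6 is equally long).

**Three steps most likely to fail**

Step 9 (the proposed new reaction). The risks are: unproductive oxidation of the ring A phenol instead of the alkene, low enantioselectivity in the hydrogen-atom transfer, thiol–ene consumption of the catalyst, and dark Markovnikov closure to a 2-methyl-2-aryl-dihydrobenzofuran. The enantiomeric excess of 14 is checked by chiral HPLC and can be raised by recrystallisation.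
Fallback with known chemistry, setting out from 13 and returning at 14: copper-catalysed enantioselective protoboration of the 1,1-disubstituted aryl alkene (CuCl, chiral imidazolinium-derived NHC ligand, NaOtBu, B2pin2, MeOH, THF, −50 °C) gives the primary boronate (S)-3-(benzyloxy)-6-{2-[2,5-bis(benzyloxy)-3,4-dimethoxyphenyl]-3-(4,4,5,5-tetramethyl-1,3,2-dioxaborolan-2-yl)propyl}-2,4-dimethoxyphenol F3. Oxidation with NaBO3·4H2O in THF/H2O gives the diol (S)-3-(benzyloxy)-6-{2-[2,5-bis(benzyloxy)-3,4-dimethoxyphenyl]-3-hydroxypropyl}-2,4-dimethoxyphenol F4. Intramolecular Mitsunobu etherification (PPh3, DIAD, THF) then closes ring C at the primary carbinol without touching the stereocentre and delivers 14.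

Step 6 (carbomagnesiation with a hindered, electron-rich aryl Grignard reagent). The risks are sluggish magnesium insertion, protonation of the Grignard reagent and low conversion of the alkyne.
Fallback, setting out from 7 and returning at 11: Miyaura borylation (Pd(dppf)Cl2, B2pin2, KOAc, 1,4-dioxane, 90 °C) gives the boronate 2-[2,5-bis(benzyloxy)-3,4-dimethoxyphenyl]-4,4,5,5-tetramethyl-1,3,2-dioxaborolane F1. Suzuki–Miyaura coupling of F1 with commercial 2-bromoprop-2-en-1-ol (Pd(PPh3)4, K2CO3, 1,4-dioxane/H2O, 80 °C) gives 11.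

Step 8 (thermal Claisen rearrangement of a heavily substituted ether). The risks are decomposition at 185 °C and cyclisation of 13 to the dihydrobenzofuran.
Fallback, setting out from 11 and 4, bypassing 12 and returning at 13: Appel bromination of 11 (CBr4, PPh3, CH2Cl2, 0 °C) gives the allylic bromide 1,4-bis(benzyloxy)-5-(3-bromoprop-1-en-2-yl)-2,3-dimethoxybenzene F2. Direct ortho-C-allylation of the sodium phenoxide of 4 with F2 in a non-polar medium (NaH, toluene, rt to 50 °C) gives 13 at the only free ortho carbon; any O-alkylated by-product is 12 itself and can be recycled.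

**Further compounds**
F1 | step 6 | 2-[2,5-bis(benzyloxy)-3,4-dimethoxyphenyl]-4,4,5,5-tetramethyl-1,3,2-dioxaborolane | COc1c(OCc2ccccc2)cc(B2OC(C)(C)C(C)(C)O2)c(OCc2ccccc2)c1OC
F2 | step 8 | 1,4-bis(benzyloxy)-5-(3-bromoprop-1-en-2-yl)-2,3-dimethoxybenzene | C=C(CBr)c1cc(OCc2ccccc2)c(OC)c(OC)c1OCc1ccccc1
F3 | step 9 | (S)-3-(benzyloxy)-6-{2-[2,5-bis(benzyloxy)-3,4-dimethoxyphenyl]-3-(4,4,5,5-tetramethyl-1,3,2-dioxaborolan-2-yl)propyl}-2,4-dimethoxyphenol | COc1c(OC)c(OCc2ccccc2)c([C@@H](CB2OC(C)(C)C(C)(C)O2)Cc2cc(OC)c(OCc3ccccc3)c(OC)c2O)cc1OCc1ccccc1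
F4 | step 9 | (S)-3-(benzyloxy)-6-{2-[2,5-bis(benzyloxy)-3,4-dimethoxyphenyl]-3-hydroxypropyl}-2,4-dimethoxyphenol | COc1c(OC)c(OCc2ccccc2)c([C@@H](CO)Cc2cc(OC)c(OCc3ccccc3)c(OC)c2O)cc1OCc1ccccc1
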